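The numbers in the tables come from a simulation for an exercise, and the scatter is random.

The ash run is your ruler, but it reads E in percent of its own charge of L, so turn its readings into mM before you carry them to another flask.

| flask | L | X | temperature | remark | time |
|---|---|---|---|---|---|
| ash | 6.7 mM | 0.15 mM | 25 °C | run made earlier |  |
| eta | 10 mM | 0.60 mM | 5 °C |  | 25 min |
| alpha | 10 mM | 0.15 mM | 25 °C |  | 25 min |

ash run (percent of the L charged)

| time / min | E / % |
|---|---|
| 2.50 | 0 |
| 5.00 | 2.7 |
| 8.00 | 6.7 |
| 10.0 | 11.7 |
| 12.0 | 16.2 |
| 15.0 | 22.6 |

(standard deviation of a reading: 1 percentage point)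

- L is a solid; its amount is given per volume of the solution
- at the start none of L is in solution
- what has only dissolved of L counts as not reacted
- the earlier runs do not show what temperature does; that part of a forecast is a guess
- no earlier run changes the charge of X; that part of a forecast is a guess

- the winner by amount of E, in percent of the L charged; "neither" if no more than 2 percentage points parts them (eta / alpha / neither)
- how much E is there at the end, in percent of the L charged: eta
- how much E is there at the end, in percent of the L charged: alpha

In the ash run, E reads 0% at 2.50 min, so the curve starts flat: this is the induction period. From 8.00 min to 15.0 min it climbs nearly straight, with slope 0.152 mM min⁻¹. Run back, that line meets zero at 5.05 min, but the reading of 2.7% at 5.00 min shows a rounded knee.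

Now join the ends. The upper bound is the charge, and the line would reach alpha's 10 mM at 70.8 min, later than the asked 25 min, so alpha should still be on the straight stretch. I assume that the slope in mM/min ignores the charge of L, which one charge cannot test. Then c(E) at 25 min is 3.04 mM; call this the line amount. For alpha it means 30.4%. Eta has the same charge of L but other X and temperature, which the ash run cannot price, so I give it no number.

The forecast names alpha as the winner, with 20% (7% to 42%) for eta and 33% (26% to 46%) for alpha, above my figure, and it reasons that “the same absolute rate at 10 mM L gives about 30% of the charge”.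

The flask gives 36.0% for alpha and 10.6% for eta, so alpha wins. The ash flask at 25 min stands at 53.7% of its smaller charge, which is 3.60 mM, against 3.60 mM in alpha. Measured against the line amount, alpha holds 1.18 of it and eta 0.350.

    G → Q (k = 0.437 min⁻¹, Ea = 80.0 kJ mol⁻¹)
    X + Q → X + E (k = 861 M⁻¹ min⁻¹, Ea = 51.0 kJ mol⁻¹)
    2 G → Z (k = 9.86 M⁻¹ min⁻¹, Ea = 58.0 kJ mol⁻¹)
    L ⇌ G, rate k4*(cs4 - [G]) while solid is left; crystals form when [G] > cs4 (solubility = 5.10 mM, k = 0.0515 min⁻¹)
    E → J (k = 2.66 × 10⁻⁴ min⁻¹, Ea = 109 kJ mol⁻¹)
    (constants at 25 °C)

Take a neighbour flask, which is eta with 6.0 mM of L. The line amount times eta's 0.350, spread over that charge, gives 17.7%. The computed flask gives 17.7%.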